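A leftover starts this reckoning: what remains of each substrate in a flask.

the same everywhere: left-handed substrate 0.014 M; right-handed substrate 0.014 M; reagent 0.0154 M (in portions, 2)

| flask | free catalyst | added ligand | remark | time |
|---|---|---|---|---|
| delta | 0.70 mM | 0.34 mM | run made earlier; portions every 10 min |  |
| theta | 0.70 mM | 0.52 mM | run made earlier; portions every 10 min |  |
| gamma | 0.35 mM | 0.69 mM | run made earlier; portions every 10 min |  |
| flask | 0.70 mM | 0.69 mM | the portions of reagent follow each other after 10 min, the first at the start | 30 min |

| run | time / min | left-handed product / % | right-handed substrate / % |
|---|---|---|---|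
| delta | 3.00 | 2 | 44 |
| delta | 6.00 | 6 | 42 |
| delta | 10.0 | 7 | 40 |
| delta | 15.0 | 15 | 34 |
| delta | 20.0 | 20 | 30 |
| delta | 25.0 | 24 | 29 |
| theta | 2.00 | 6 | 51 |
| theta | 3.00 | 6 | 49 |
| theta | 4.00 | 4 | 44 |
| theta | 6.00 | 7 | 43 |
| theta | 10.0 | 10 | 42 |
| theta | 15.0 | 18 | 36 |
| theta | 25.0 | 24 | 31 |
| gamma | 5.00 | 7 | 45 |
| gamma | 10.0 | 7 | 46 |
| gamma | 15.0 | 11 | 41 |
| gamma | 20.0 | 14 | 40 |
| gamma | 25.0 | 18 | 37 |

(each reading ± 1.5 percentage points)

- the left-handed product in the flask at 30 min, as a percentage of the left-handed substrate and right-handed substrate together charged
- the right-handed substrate in the flask at 30 min, as a percentage of the left-handed substrate and right-handed substrate together charged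
- the right-handed product in the flask at 30 min, as a percentage of the left-handed substrate and right-handed substrate together charged
- the left-handed substrate in the flask at 30 min, as a percentage of the left-handed substrate and right-handed substrate together charged
- concentration of reagent at 30 min, in M

- free catalyst is single-handed; left-handed substrate and right-handed substrate are mirror images of each other, charged as a racemate, each of them at the stated concentration
- the numbers in the tables scatter by 1.5 percentage points (one standard deviation)

Each substrate is charged as 50.0% of the total, so the left-handed substrate remaining is that share less the left-handed product. Suppose each substrate is consumed at a rate proportional to its own concentration, with catalyst and reagent common to both rates. Dividing one rate by the other then removes time, and with it the portions: the logarithm of the fraction of left-handed substrate left, over the same logarithm for the right-handed substrate, is a constant s, the selectivity factor. At 25.0 min the delta run gives 1.20; at 25.0 min the theta run gives 1.37; at 25.0 min the gamma run gives 1.48.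

Next comes the amount consumed. At 25.0 min, the readings put the substrates consumed at 45.0% in delta and 43.0% in theta. Continuing that line to the flask's ligand gives 41.1%. Taking one reagent per substrate, and a charge of 55.0% on the same scale, this reckoning has 13.9% of reagent in the flask at 25.0 min. Theta's leftover reagent, read between 15.0 min and 25.0 min, decays at 0.0651 min⁻¹, and that rate brings the estimate to 10.0% at 30 min, or 0.00281 M. The fraction of substrate left overall is then f = 55.0%.

Placing the two fractions around f, the right-handed fraction is f raised to two divided by one plus s. Theta's ratio gives 30.2% right-handed substrate. That is the weak link, one ratio from two readings, each scattered by 1.5 percentage points. Under the supposition catalyst cancels in the ratio, so gamma may join, and the mean of the three readings, taken across their different ligand charges, is the selectivity factor carried on, s = 1.35. This reckoning commits to 30.1% right-handed substrate, 25.2% left-handed substrate, 24.8% left-handed product and 19.9% right-handed product.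

The forecast gives 26.3% left-handed product, 29.3% right-handed substrate, 20.7% right-handed product, 23.7% left-handed substrate and 0.0022 M reagent. It holds that “Added ligand has little effect on rate” and takes s as about 1.4. Its reagent stands lower than the 0.00281 M reckoned here.

The flask gives 24.1% left-handed product, 29.3% right-handed substrate, 20.2% right-handed product, 25.7% left-handed substrate and 0.00301 M reagent.

    free catalyst + left-handed substrate ⇌ catalyst intermediate A (K = 31.0 M⁻¹, k = 1100 M⁻¹ min⁻¹)
    free catalyst + right-handed substrate ⇌ catalyst intermediate B (K = 70.0 M⁻¹, k = 280 M⁻¹ min⁻¹)
    reagent + catalyst intermediate A → free catalyst + left-handed product (k = 470 M⁻¹ min⁻¹)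
    reagent + catalyst intermediate B → free catalyst + right-handed product (k = 200 M⁻¹ min⁻¹)
    free catalyst + added ligand ⇌ idle complex (K = 6300 M⁻¹, k = 62.0 M⁻¹ min⁻¹)

Set on the 55.0% of substrate that the flask still holds at 30 min, the carried s puts its right-handed substrate at 30.1%, beside the 29.3% found. The flask is not at rest: 19.5% of the reagent remains at 30 min, and at 300 min the amount is 0%. With the whole charge of reagent consumed, s puts the right-handed substrate at 25.3%. Ten times the time holds 24.0% right-handed substrate, 20.6% left-handed substrate, 25.7% right-handed product and 29.3% left-handed product.

The data were generated by integration from invented constants; scatter was added.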